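**Retrosynthetic overview**

1. The strategy rests on C2 of unit 1 (the flavanone with the 4-methoxyphenyl group; rings A and C, unprimed atoms; unit 2 is primed). C2 is a benzylic carbon on the ring oxygen O1, which makes it the CH2 of an aryl 4-methoxybenzyl ether, and C3 is alpha to the C4 ketone and bonded to C3'.
2. The last skeletal bond is C2–C3. A dirhodium carbenoid at C3, formed from the alpha-diazo ketone, inserts into a C–H bond of the ortho O–CH2 group (1,6 C–H insertion). This closes ring C of unit 1 and sets C2 and C3 (cis).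
3. The diazo ketone comes from the 1,4-diketone by detrifluoroacetylative diazo transfer. The C3–C3' bond comes from trans-selective alkylation of the enolate of flavanone unit 2 with the alpha-bromo ketone of the protected acetophenone.
4. Ring C' of unit 2 is made first as 5,7-bis(benzyloxy)chromone, and C2' is then set by enantioselective rhodium-catalysed conjugate arylation. Both halves start from 2',4',6'-trihydroxyacetophenone.
5. Ring order: ring C' (unit 2), then the C3–C3' bond, then ring C of unit 1 (key step), then desilylation and hydrogenolysis.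

Key step: step 9

**Remarks on the chemistry**

- The para oxygen of ring A of unit 1 carries a second 4-methoxybenzyl group (one etherification for both oxygens). It cannot reach the carbenoid and is removed in the final hydrogenolysis.
- The sense of induction of (R)-MeO-F12-BIPHEP in step 3 is assumed as written. If it proves opposite on this substrate, its mirror image is used. In step 9, the enantiomer of Rh2(PTTL)4 that gives the drawn configuration is chosen by trial.

**Route**

Step 1
Reactants: 1 2',4',6'-trihydroxyacetophenone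
Product: 2 1-[2,4-bis(benzyloxy)-6-hydroxyphenyl]ethan-1-one
Conditions: BnBr (2.1 equiv), K2CO3, DMF, 0 °C to rt
Reagents that add atoms: benzyl bromide BrCc1ccccc1
Why: Williamson etherification should alkylate the para and one ortho hydroxyl, while the second ortho hydroxyl, hydrogen-bonded to the acetyl carbonyl, stays free.

Step 2
Reactants: 2 1-[2,4-bis(benzyloxy)-6-hydroxyphenyl]ethan-1-one
Product: 4 5,7-bis(benzyloxy)-4H-chromen-4-one, via enaminone 3 (not isolated)
Conditions: Me2NCH(OMe)2, toluene, 95 °C; then conc. HCl, CH2Cl2, rt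
Reagents that add atoms: N,N-dimethylformamide dimethyl acetal COC(OC)N(C)C
Why: Enaminone condensation at the methyl ketone followed by acid-promoted addition–elimination of the free phenol (loss of dimethylamine) is the standard chromone annulation and closes ring C' of unit 2.

Step 3
Reactants: 4 5,7-bis(benzyloxy)-4H-chromen-4-one; 5 4-(benzyloxy)phenylboronic acid
Product: 6 (2R)-5,7-bis(benzyloxy)-2-[4-(benzyloxy)phenyl]chroman-4-one
Conditions: [Rh(OH)(cod)]2 (2 mol %), (R)-MeO-F12-BIPHEP [2,2'-bis(bis(3,4,5-trifluorophenyl)phosphino)-6,6'-dimethoxy-1,1'-biphenyl] (4.4 mol %), 5 (2.5 equiv), toluene/H2O 10:1, 30 °C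
Reagents that add atoms: none
Why: Hayashi–Miyaura-type conjugate arylation through an aryl–rhodium species (monovalent rhodium) whose electron-poor chiral bisphosphine should differentiate the enone faces and set C2' as R, the near-neutral, low-temperature conditions keeping the flavanone from ring opening.

Step 4
Reactants: 1 2',4',6'-trihydroxyacetophenone; 7 4-methoxybenzyl chloride
Product: 8 1-{2-hydroxy-4,6-bis[(4-methoxybenzyl)oxy]phenyl}ethan-1-one
Conditions: 7 (2.1 equiv), K2CO3, Bu4NI (cat.), DMF, rt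
Reagents that add atoms: none
Why: Williamson etherification with the same selectivity as in step 1 should leave the chelated ortho hydroxyl free, and the ortho ether installed here later supplies C2 and the 4-methoxyphenyl ring.

Step 5
Reactants: 8 1-{2-hydroxy-4,6-bis[(4-methoxybenzyl)oxy]phenyl}ethan-1-one
Product: 9 1-{2,4-bis[(4-methoxybenzyl)oxy]-6-[(triisopropylsilyl)oxy]phenyl}ethan-1-one
Conditions: iPr3SiOTf (1.2 equiv), 2,6-lutidine, CH2Cl2, 0 °C to rt
Reagents that add atoms: triisopropylsilyl trifluoromethanesulfonate CC(C)[Si](C(C)C)(C(C)C)OS(=O)(=O)C(F)(F)F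
Why: Silylation of the hindered, chelated phenol with a silyl triflate and a non-nucleophilic base should give an ortho substituent that has no C–H bond alpha to oxygen.

Step 6
Reactants: 9 1-{2,4-bis[(4-methoxybenzyl)oxy]-6-[(triisopropylsilyl)oxy]phenyl}ethan-1-one
Product: 11 2-bromo-1-{2,4-bis[(4-methoxybenzyl)oxy]-6-[(triisopropylsilyl)oxy]phenyl}ethan-1-one, via silyl enol ether 10 (not isolated)
Conditions: Me3SiOTf, Et3N, CH2Cl2, 0 °C; solvent exchange; then NBS, NaHCO3, THF, −78 to 0 °C
Reagents that add atoms: N-bromosuccinimide O=C1CCC(=O)N1Br; trimethylsilyl trifluoromethanesulfonate C[Si](C)(C)OS(=O)(=O)C(F)(F)F (silicon kept only in 10)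
Why: Soft enolisation to the trimethylsilyl enol ether followed by electrophilic bromination should place bromine on the side chain, because the enol ether is far more nucleophilic than the electron-rich ring and no free enolate is formed next to the aryl silyl ether.

Step 7
Reactants: 6 (2R)-5,7-bis(benzyloxy)-2-[4-(benzyloxy)phenyl]chroman-4-one; 11 2-bromo-1-{2,4-bis[(4-methoxybenzyl)oxy]-6-[(triisopropylsilyl)oxy]phenyl}ethan-1-one
Product: 13 (2R,3S)-5,7-bis(benzyloxy)-2-[4-(benzyloxy)phenyl]-3-(2-{2,4-bis[(4-methoxybenzyl)oxy]-6-[(triisopropylsilyl)oxy]phenyl}-2-oxoethyl)chroman-4-one (2,3-trans), via lithium enolate 12 (not isolated)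
Conditions: LiN(SiMe3)2 (1.05 equiv), THF, −78 °C; then 11 (1.1 equiv), −78 to −40 °C; AcOH quench at −78 °C
Reagents that add atoms: none
Why: SN2 alkylation of the ketone enolate by the alpha-bromo ketone (its carbonyl shielded by two ortho substituents) forms C3–C3', the electrophile entering anti to the C2' aryl group so that C3' is set trans to C2' (also the thermodynamically preferred isomer), while the low temperature holds back E1cB opening of ring C'.

Step 8
Reactants: 13 (2R,3S)-5,7-bis(benzyloxy)-2-[4-(benzyloxy)phenyl]-3-(2-{2,4-bis[(4-methoxybenzyl)oxy]-6-[(triisopropylsilyl)oxy]phenyl}-2-oxoethyl)chroman-4-one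
Product: 16 (2R,3S)-5,7-bis(benzyloxy)-2-[4-(benzyloxy)phenyl]-3-(1-diazo-2-{2,4-bis[(4-methoxybenzyl)oxy]-6-[(triisopropylsilyl)oxy]phenyl}-2-oxoethyl)chroman-4-one, via lithium enolate 14 (not isolated), via trifluoroacetyl diketone 15 (not isolated)
Conditions: LiN(SiMe3)2 (1.1 equiv), THF, −78 °C; CF3CO2CH2CF3, −78 °C; 5% HCl wash; then MsN3, Et3N, H2O (1 equiv), MeCN, rt
Reagents that add atoms: methanesulfonyl azide CS(=O)(=O)N=[N+]=[N-]; 2,2,2-trifluoroethyl trifluoroacetate O=C(OCC(F)(F)F)C(F)(F)F (trifluoroacetyl kept only in 15)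
Why: In this detrifluoroacetylative (deacylative Regitz) diazo transfer, kinetic deprotonation should occur at the less hindered side-chain methylene and not at the C3' methine, Claisen trifluoroacetylation then activates that carbon, and the sulfonyl azide transfers N2 with loss of the trifluoroacetyl group without touching C2' or C3'.

Step 9
Reactants: 16 (2R,3S)-5,7-bis(benzyloxy)-2-[4-(benzyloxy)phenyl]-3-(1-diazo-2-{2,4-bis[(4-methoxybenzyl)oxy]-6-[(triisopropylsilyl)oxy]phenyl}-2-oxoethyl)chroman-4-one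
Product: 17 (2S,3S)-3-{(2R,3S)-5,7-bis(benzyloxy)-2-[4-(benzyloxy)phenyl]-4-oxochroman-3-yl}-7-[(4-methoxybenzyl)oxy]-2-(4-methoxyphenyl)-5-[(triisopropylsilyl)oxy]chroman-4-one
Conditions: Rh2(PTTL)4 (2 mol %, enantiomer selected for the (2S,3S) product; PTTL = N-phthaloyl-tert-leucinate, C6H4(CO)2N–CH(CMe3)–CO2), CH2Cl2, 4 Å sieves, slow addition of 16 at −40 °C, then to 0 °C
Reagents that add atoms: none
Why: The dirhodium tetracarboxylate (divalent rhodium) expels N2 from the diazo ketone to give an electrophilic carbenoid at C3, which inserts through a concerted, asynchronous three-centre (hydride-transfer-like) transition state into a C–H bond of the ortho O–CH2 group and forms C2–C3; the closest known reaction type is the dirhodium-catalysed C–H insertion of 2-(benzyloxy)aryl alpha-diazo ketones to cis-2,3-disubstituted chroman-4-ones. Ring C of unit 1 closes by this 1,6-insertion (six-membered transition state with the aryl ketone as rigid tether), so the former protecting group becomes C2 with its 4-methoxyphenyl substituent. C2 and C3 are created in the same event: the compact transition state, with the 4-methoxyphenyl group turned away from the carboxylate wall, should give the kinetic 2,3-cis isomer, and the neutral conditions leave the epimerisable C3 untouched. The absolute sense (2S,3S) depends on which carbenoid face meets the C–H bond; this is meant to be decided by the chiral phthalimido carboxylate ligands, with the resident C3' centre as a second element that the chosen catalyst antipode reinforces. The step needs chemoselectivity over 1,2-hydride shift from C3', oxonium ylide formation and other C–H bonds: the C3'–H bond is made electron-poor by the C4' ketone and is held in the carbenoid plane by the bulky ligands, the inserting methylene is activated by both the ether oxygen and the 4-methoxyphenyl ring, the other ortho oxygen carries a silyl group without alpha C–H bonds, and the remaining benzylic ethers are out of reach (para position of ring A) or would need a seven-membered transition state (5'-O-benzyl).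

Step 10
Reactants: 17 (2S,3S)-3-{(2R,3S)-5,7-bis(benzyloxy)-2-[4-(benzyloxy)phenyl]-4-oxochroman-3-yl}-7-[(4-methoxybenzyl)oxy]-2-(4-methoxyphenyl)-5-[(triisopropylsilyl)oxy]chroman-4-one
Product: 18 (2S,3S)-3-{(2R,3S)-5,7-bis(benzyloxy)-2-[4-(benzyloxy)phenyl]-4-oxochroman-3-yl}-5-hydroxy-7-[(4-methoxybenzyl)oxy]-2-(4-methoxyphenyl)chroman-4-one
Conditions: Bu4NF/AcOH (1:1), THF, 0 °C
Reagents that add atoms: none
Why: Fluoride-induced cleavage of the aryl silyl ether, buffered with acetic acid, should neither epimerise the cis C3 centre nor open the rings by retro-oxa-Michael reaction.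

Step 11
Reactants: 18 (2S,3S)-3-{(2R,3S)-5,7-bis(benzyloxy)-2-[4-(benzyloxy)phenyl]-4-oxochroman-3-yl}-5-hydroxy-7-[(4-methoxybenzyl)oxy]-2-(4-methoxyphenyl)chroman-4-one
Product: 19 (2S,3S)-5,7-dihydroxy-3-[(2R,3S)-5,7-dihydroxy-2-(4-hydroxyphenyl)-4-oxochroman-3-yl]-2-(4-methoxyphenyl)chroman-4-one (CNP0196568.4)
Conditions: H2 (1 atm), Pd/C (10 wt %), EtOAc/MeOH, rt, stopped at full conversion
Reagents that add atoms: none
Why: Catalytic hydrogenolysis under neutral conditions should cleave the three benzyl and the one 4-methoxybenzyl aryl ethers, which are far more labile than the cyclic benzylic C2–O and C2'–O bonds, so that all four stereocentres are retained.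

**Compound list**

1 | 2',4',6'-trihydroxyacetophenone | CC(=O)c1c(O)cc(O)cc1O | starting material
2 | 1-[2,4-bis(benzyloxy)-6-hydroxyphenyl]ethan-1-one | CC(=O)c1c(O)cc(OCc2ccccc2)cc1OCc1ccccc1 | intermediate
3 | (E)-1-[2,4-bis(benzyloxy)-6-hydroxyphenyl]-3-(dimethylamino)prop-2-en-1-one | CN(C)/C=C/C(=O)c1c(O)cc(OCc2ccccc2)cc1OCc1ccccc1 | intermediate (not isolated)
4 | 5,7-bis(benzyloxy)-4H-chromen-4-one | O=c1ccoc2cc(OCc3ccccc3)cc(OCc3ccccc3)c12 | intermediate
5 | 4-(benzyloxy)phenylboronic acid | OB(O)c1ccc(OCc2ccccc2)cc1 | starting material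
6 | (2R)-5,7-bis(benzyloxy)-2-[4-(benzyloxy)phenyl]chroman-4-one | O=C1C[C@H](c2ccc(OCc3ccccc3)cc2)Oc2cc(OCc3ccccc3)cc(OCc3ccccc3)c12 | intermediate
7 | 4-methoxybenzyl chloride | COc1ccc(CCl)cc1 | starting material
8 | 1-{2-hydroxy-4,6-bis[(4-methoxybenzyl)oxy]phenyl}ethan-1-one | CC(=O)c1c(O)cc(OCc2ccc(OC)cc2)cc1OCc1ccc(OC)cc1 | intermediate
9 | 1-{2,4-bis[(4-methoxybenzyl)oxy]-6-[(triisopropylsilyl)oxy]phenyl}ethan-1-one | CC(=O)c1c(O[Si](C(C)C)(C(C)C)C(C)C)cc(OCc2ccc(OC)cc2)cc1OCc1ccc(OC)cc1 | intermediate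
10 | trimethylsilyl enol ether of 9 | C=C(O[Si](C)(C)C)c1c(O[Si](C(C)C)(C(C)C)C(C)C)cc(OCc2ccc(OC)cc2)cc1OCc1ccc(OC)cc1 | intermediate (not isolated)
11 | 2-bromo-1-{2,4-bis[(4-methoxybenzyl)oxy]-6-[(triisopropylsilyl)oxy]phenyl}ethan-1-one | BrCC(=O)c1c(O[Si](C(C)C)(C(C)C)C(C)C)cc(OCc2ccc(OC)cc2)cc1OCc1ccc(OC)cc1 | intermediate
12 | lithium enolate of 6 (lithium (2R)-5,7-bis(benzyloxy)-2-[4-(benzyloxy)phenyl]-2H-chromen-4-olate) | [Li+].[O-]C1=C[C@H](c2ccc(OCc3ccccc3)cc2)Oc2cc(OCc3ccccc3)cc(OCc3ccccc3)c12 | intermediate (not isolated)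
13 | (2R,3S)-5,7-bis(benzyloxy)-2-[4-(benzyloxy)phenyl]-3-(2-{2,4-bis[(4-methoxybenzyl)oxy]-6-[(triisopropylsilyl)oxy]phenyl}-2-oxoethyl)chroman-4-one | COc1ccc(COc2cc(OCc3ccc(OC)cc3)cc(O[Si](C(C)C)(C(C)C)C(C)C)c2C(=O)C[C@@H]2C(=O)c3c(OCc4ccccc4)cc(OCc4ccccc4)cc3O[C@H]2c2ccc(OCc3ccccc3)cc2)cc1 | intermediate
14 | lithium enolate of 13 at the side-chain methylene | COc1ccc(COc2cc(OCc3ccc(OC)cc3)cc(O[Si](C(C)C)(C(C)C)C(C)C)c2C([O-])=C[C@@H]2C(=O)c3c(OCc4ccccc4)cc(OCc4ccccc4)cc3O[C@H]2c2ccc(OCc3ccccc3)cc2)cc1.[Li+] | intermediate (not isolated)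
15 | trifluoroacetyl derivative of 13 at the side-chain methylene (epimers at the new carbon, largely enolised) | COc1ccc(COc2cc(OCc3ccc(OC)cc3)cc(O[Si](C(C)C)(C(C)C)C(C)C)c2C(=O)C(C(=O)C(F)(F)F)[C@@H]2C(=O)c3c(OCc4ccccc4)cc(OCc4ccccc4)cc3O[C@H]2c2ccc(OCc3ccccc3)cc2)cc1 | intermediate (not isolated)
16 | (2R,3S)-5,7-bis(benzyloxy)-2-[4-(benzyloxy)phenyl]-3-(1-diazo-2-{2,4-bis[(4-methoxybenzyl)oxy]-6-[(triisopropylsilyl)oxy]phenyl}-2-oxoethyl)chroman-4-one | COc1ccc(COc2cc(OCc3ccc(OC)cc3)cc(O[Si](C(C)C)(C(C)C)C(C)C)c2C(=O)C(=[N+]=[N-])[C@@H]2C(=O)c3c(OCc4ccccc4)cc(OCc4ccccc4)cc3O[C@H]2c2ccc(OCc3ccccc3)cc2)cc1 | intermediate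
17 | (2S,3S)-3-{(2R,3S)-5,7-bis(benzyloxy)-2-[4-(benzyloxy)phenyl]-4-oxochroman-3-yl}-7-[(4-methoxybenzyl)oxy]-2-(4-methoxyphenyl)-5-[(triisopropylsilyl)oxy]chroman-4-one | COc1ccc([C@H]2Oc3cc(OCc4ccc(OC)cc4)cc(O[Si](C(C)C)(C(C)C)C(C)C)c3C(=O)[C@H]2[C@@H]2C(=O)c3c(OCc4ccccc4)cc(OCc4ccccc4)cc3O[C@H]2c2ccc(OCc3ccccc3)cc2)cc1 | intermediate
18 | (2S,3S)-3-{(2R,3S)-5,7-bis(benzyloxy)-2-[4-(benzyloxy)phenyl]-4-oxochroman-3-yl}-5-hydroxy-7-[(4-methoxybenzyl)oxy]-2-(4-methoxyphenyl)chroman-4-one | COc1ccc([C@H]2Oc3cc(OCc4ccc(OC)cc4)cc(O)c3C(=O)[C@H]2[C@@H]2C(=O)c3c(OCc4ccccc4)cc(OCc4ccccc4)cc3O[C@H]2c2ccc(OCc3ccccc3)cc2)cc1 | intermediate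
19 | (2S,3S)-5,7-dihydroxy-3-[(2R,3S)-5,7-dihydroxy-2-(4-hydroxyphenyl)-4-oxochroman-3-yl]-2-(4-methoxyphenyl)chroman-4-one | COc1ccc([C@H]2Oc3cc(O)cc(O)c3C(=O)[C@H]2[C@@H]2C(=O)c3c(O)cc(O)cc3O[C@H]2c2ccc(O)cc2)cc1 | target

**Step count**

Total: 11 steps (steps 1–3 and steps 4–6 are parallel branches).
Longest linear sequence: 8 steps (steps 1, 2, 3, 7, 8, 9, 10, 11; the branch through steps 4, 5, 6 is equally long).

**Steps most likely to fail, with fallbacks**

Step 9 (carbenoid C–H insertion). What may go wrong: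
- 1,2-hydride migration from C3' to the carbenoid carbon;
- attack of an ortho oxygen on the carbenoid (oxonium ylide) followed by 1,2-shift of the 4-methoxybenzyl group or transfer of silicon;
- aromatic substitution on ring B';
- poor discrimination of the two carbenoid faces if catalyst and C3' centre are mismatched;
- erosion of the cis selectivity.

The fallback sets out from 13 and comes back at 19; it builds ring C of unit 1 by chromone annulation and conjugate arylation. Buffered fluoride (Bu4NF/AcOH, THF, 0 °C) would free the ortho phenol to give the hydroxy diketone F1. Condensation of its only methylene with N,N-dimethylformamide dimethyl acetal (toluene, 90 °C) would give the enaminone F2, which should close in warm acetic acid to the 3-substituted chromone F3. Copper-mediated conjugate addition of 4-MeOC6H4MgBr (CuBr·SMe2, Me3SiCl, THF, −78 °C) would bring in the C2 aryl group as the silyl enol ether F4. Kinetic protonation (Bu4NF/AcOH, −78 °C) on the face away from the new aryl group should then give the cis-2,3 chromanone F5, the 5-O-(4-methoxybenzyl) analogue of 17. The face of the aryl addition would rest on the C3' centre, so diastereomers might have to be separated. Hydrogenolysis of F5 as in step 11 would give 19.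

Step 8 (diazo transfer). What may go wrong:
- enolisation towards the C3' methine, with beta-elimination of the ring phenoxide and loss of the C2' configuration;
- migration of the silyl group from the phenol oxygen to the enolate oxygen;
- base-induced isomerisation of the diazo ketone through the C3' enolate.

The fallback sets out from 13 and comes back at 16 without strong base. Heating 13 with tert-butoxybis(dimethylamino)methane in toluene (80 °C) would condense only the methylene, since the C3' methine cannot form an enaminone, and give the enaminone F6. Diazo transfer to this vinylogous amide with 4-toluenesulfonyl azide (CH2Cl2, rt) would give 16, the aminomethylene carbon leaving as the N-sulfonyl formamidine.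

Step 7 (enolate alkylation). What may go wrong:
- E1cB opening of ring C' from the enolate, with racemisation of C2';
- proton transfer from the bromide to the enolate, followed by over-alkylation;
- O-alkylation.

The fallback sets out from 6 and comes back at 13 without a free enolate. Soft enolisation (Me3SiOTf, Et3N, CH2Cl2, 0 °C) would give the silyl enol ether F7. Visible-light photoredox radical alkylation with bromide 11 (fac-Ir(ppy)3, 2,6-lutidine, MeCN, blue light) would add the alpha-keto radical to C3' anti to the C2' aryl group; oxidation of the adduct radical and loss of the silyl group would give 13.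

**Further compounds**

F1 | step 9 | (2R,3S)-5,7-bis(benzyloxy)-2-[4-(benzyloxy)phenyl]-3-(2-{2-hydroxy-4,6-bis[(4-methoxybenzyl)oxy]phenyl}-2-oxoethyl)chroman-4-one | COc1ccc(COc2cc(OCc3ccc(OC)cc3)cc(O)c2C(=O)C[C@@H]2C(=O)c3c(OCc4ccccc4)cc(OCc4ccccc4)cc3O[C@H]2c2ccc(OCc3ccccc3)cc2)cc1
F2 | step 9 | dimethylaminomethylene derivative (enaminone) of F1 at the side-chain methylene | COc1ccc(COc2cc(OCc3ccc(OC)cc3)cc(O)c2C(=O)C(=CN(C)C)[C@@H]2C(=O)c3c(OCc4ccccc4)cc(OCc4ccccc4)cc3O[C@H]2c2ccc(OCc3ccccc3)cc2)cc1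
F3 | step 9 | 3-{(2R,3S)-5,7-bis(benzyloxy)-2-[4-(benzyloxy)phenyl]-4-oxochroman-3-yl}-5,7-bis[(4-methoxybenzyl)oxy]-4H-chromen-4-one | O=c1c([C@@H]2C(=O)c3c(OCc4ccccc4)cc(OCc4ccccc4)cc3O[C@H]2c2ccc(OCc3ccccc3)cc2)coc2cc(OCc3ccc(OC)cc3)cc(OCc3ccc(OC)cc3)c12
F4 | step 9 | 4-(trimethylsilyloxy)-2H-chromene from conjugate arylation of F3 (2-(4-methoxyphenyl), configuration at C2 as in 19) | COc1ccc([C@H]2Oc3cc(OCc4ccc(OC)cc4)cc(OCc4ccc(OC)cc4)c3C(O[Si](C)(C)C)=C2[C@@H]2C(=O)c3c(OCc4ccccc4)cc(OCc4ccccc4)cc3O[C@H]2c2ccc(OCc3ccccc3)cc2)cc1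
F5 | step 9 | (2S,3S)-3-{(2R,3S)-5,7-bis(benzyloxy)-2-[4-(benzyloxy)phenyl]-4-oxochroman-3-yl}-5,7-bis[(4-methoxybenzyl)oxy]-2-(4-methoxyphenyl)chroman-4-one | COc1ccc([C@H]2Oc3cc(OCc4ccc(OC)cc4)cc(OCc4ccc(OC)cc4)c3C(=O)[C@H]2[C@@H]2C(=O)c3c(OCc4ccccc4)cc(OCc4ccccc4)cc3O[C@H]2c2ccc(OCc3ccccc3)cc2)cc1
F6 | step 8 | dimethylaminomethylene derivative (enaminone) of 13 at the side-chain methylene | COc1ccc(COc2cc(OCc3ccc(OC)cc3)cc(O[Si](C(C)C)(C(C)C)C(C)C)c2C(=O)C(=CN(C)C)[C@@H]2C(=O)c3c(OCc4ccccc4)cc(OCc4ccccc4)cc3O[C@H]2c2ccc(OCc3ccccc3)cc2)cc1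
F7 | step 7 | trimethylsilyl enol ether of 6 ((2R)-5,7-bis(benzyloxy)-2-[4-(benzyloxy)phenyl]-4-(trimethylsilyloxy)-2H-chromene) | C[Si](C)(C)OC1=C[C@H](c2ccc(OCc3ccccc3)cc2)Oc2cc(OCc3ccccc3)cc(OCc3ccccc3)c12
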